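**Retrosynthetic overview**
1. Target ⇐ O-acylation of the (5E)-5-ylidene-3-methyltetronic acid with 15-methylhexadecanoic acid.
2. Butenolide ring (the only ring made, the furan is bought) ⇐ Lacey–Dieckmann closure of an (E)-α-(propanoyloxy)acrylate. Its enol C–O bond ⇐ light-driven nickel-catalysed coupling of propanoic acid with an (E)-α-bromoacrylate, which carries the alkene geometry into the ring.
3. (E)-α-Bromoacrylate ⇐ bromo-HWE on an α-methyl aldehyde ⇐ ester from SN2 inversion of ethyl O-triflyl-(S)-lactate by a primary Grignard reagent (sole stereocentre, chiral pool).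
4. Chain ⇐ nickel-electrocatalytic decarboxylative alkenylation of the redox-active ester of a furyl heptenoic acid with an (E)-alkenyl iodide made from 5-chloropent-1-yne.
5. Furyl heptenoic acid ⇐ geranyl acetate (selective ozonolysis/oxidation, then copper-catalysed coupling with 3-furylmethylmagnesium chloride).

Assumption: the exocyclic C=C is taken exactly as written in the SMILES (side chain cis to the acyloxy-bearing ring carbon, i.e. 5E), and compounds 4, 12, 16 and 21 are treated as catalogue chemicals.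

**Step 1**
Reactants: 1 geranyl acetate
Product: 3 (4E)-6-acetoxy-4-methylhex-4-enoic acid, via aldehyde 2 (not isolated)
Conditions: O3 (1.0 equiv), pyridine, CH2Cl2, −78 °C; solvent switch; NaClO2, NaH2PO4, 2-methylbut-2-ene, t-BuOH/H2O, 0 °C to rt
Reagents that add atoms: ozone, [O-][O+]=O; sodium chlorite, [Na+].[O-]Cl=O
Why: Selective ozonolysis attacks the electron-rich terminal trisubstituted alkene much faster than the alkene deactivated by the allylic acetate, and the aldehyde is oxidised in the same flask (Pinnick oxidation); the E-alkene comes unchanged from geranyl acetate.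

**Step 2**
Reactants: 3 (4E)-6-acetoxy-4-methylhex-4-enoic acid; 4 3-(chloromethyl)furan
Product: 6 (4E)-7-(furan-3-yl)-4-methylhept-4-enoic acid, via Grignard reagent 5 (not isolated)
Conditions: 4, Mg, THF, 0 °C to rt; separately 3, MeMgCl (1.0 equiv), THF, −30 °C; then 5 (1.4 equiv), Li2CuCl4 (5 mol%), −30 to 0 °C; aq. HCl
Reagents that add atoms: magnesium, [Mg] (stays only in intermediate 5)
Why: Copper-catalysed allylic substitution (Fouquet–Schlosser-type coupling) of the primary allylic acetate by the furylmethyl Grignard reagent occurs at the unhindered α-carbon with retention of the E-alkene, the acid being masked as its chloromagnesium carboxylate.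

**Step 3**
Reactants: 7 5-chloropent-1-yne
Product: 9 (1E)-5-chloro-1-iodo-2-methylpent-1-ene, via alkenylalane 8 (not isolated)
Conditions: AlMe3 (2 equiv), Cp2ZrCl2 (20 mol%), CH2Cl2, 0 °C to rt; then I2, THF, −30 to 0 °C
Reagents that add atoms: trimethylaluminium, C[Al](C)C; iodine, II
Why: Negishi carboalumination adds methyl and aluminium syn across the terminal alkyne (methyl to the internal carbon), and iodinolysis with retention gives the E-alkenyl iodide.

**Step 4**
Reactants: 6 (4E)-7-(furan-3-yl)-4-methylhept-4-enoic acid; 9 (1E)-5-chloro-1-iodo-2-methylpent-1-ene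
Product: 11 3-[(3E,7E)-11-chloro-4,8-dimethylundeca-3,7-dien-1-yl]furan, via redox-active ester 10 (not isolated)
Conditions: 6, N-hydroxyphthalimide, N,N′-diisopropylcarbodiimide, DMAP (cat.), CH2Cl2, rt, used crude; then 9 (2 equiv), NiCl2·6H2O (10 mol%), 2,2′-bipyridine (10 mol%), AgNO3 (30 mol%), DMF, Mg anode, carbon-foam cathode, constant current, rt
Reagents that add atoms: N-hydroxyphthalimide, O=C1c2ccccc2C(=O)N1O (stays only in intermediate 10)
Why: Nickel-electrocatalytic decarboxylative alkenylation: cathodic reduction of the N-acyloxyphthalimide releases CO2 and a primary homoallylic radical, which is captured by the alkenylnickel species formed from 9 and coupled with retention of the E geometry, while the alkyl chloride is inert.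

**Step 5**
Reactants: 11 3-[(3E,7E)-11-chloro-4,8-dimethylundeca-3,7-dien-1-yl]furan; 12 ethyl (2S)-2-{[(trifluoromethyl)sulfonyl]oxy}propanoate
Product: 14 ethyl (2S,6E,10E)-13-(furan-3-yl)-2,6,10-trimethyltrideca-6,10-dienoate, via Grignard reagent 13 (not isolated)
Conditions: 11, Mg (activated), THF, 60 °C; then 12 (1.3 equiv), ZnCl2 (5 mol%), THF, 0 °C
Reagents that add atoms: magnesium, [Mg] (stays only in intermediate 13)
Why: Zinc-catalysed SN2 alkylation of the α-triflyloxy ester by the Grignard reagent (through a triorganozincate) goes with clean inversion, so the only stereocentre comes from (S)-lactate and is (S) in 14 (the descriptor is unchanged because the CIP priorities change).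

**Step 6**
Reactants: 14 ethyl (2S,6E,10E)-13-(furan-3-yl)-2,6,10-trimethyltrideca-6,10-dienoate
Product: 15 (2S,6E,10E)-13-(furan-3-yl)-2,6,10-trimethyltrideca-6,10-dienal
Conditions: i-Bu2AlH (1.1 equiv), CH2Cl2, −78 °C; aq. potassium sodium tartrate work-up; used at once
Reagents that add atoms: none
Why: Partial ester reduction (DIBAL reduction) stops at the aluminium hemiacetal at −78 °C and gives the aldehyde on work-up without touching the α-stereocentre under these cold, non-basic conditions.

**Step 7**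
Reactants: 15 (2S,6E,10E)-13-(furan-3-yl)-2,6,10-trimethyltrideca-6,10-dienal; 16 methyl 2-[bis(2,2,2-trifluoroethoxy)phosphoryl]-2-bromoacetate
Product: 17 methyl (2E,4S,8E,12E)-2-bromo-15-(furan-3-yl)-4,8,12-trimethylpentadeca-2,8,12-trienoate
Conditions: 16 (1.1 equiv), KOt-Bu (1.05 equiv), 18-crown-6, THF, −78 °C; then 15
Reagents that add atoms: none
Why: Horner–Wadsworth–Emmons olefination with the bis(trifluoroethyl) bromophosphonoacetate (Still–Gennari-type kinetic control) gives the (E)-α-bromoacrylate with the alkyl chain cis to the ester carbon, and the preformed phosphonate anion does not epimerise the aldehyde at −78 °C.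

**Step 8**
Reactants: 17 methyl (2E,4S,8E,12E)-2-bromo-15-(furan-3-yl)-4,8,12-trimethylpentadeca-2,8,12-trienoate; 18 propanoic acid
Product: 19 methyl (2E,4S,8E,12E)-15-(furan-3-yl)-4,8,12-trimethyl-2-(propanoyloxy)pentadeca-2,8,12-trienoate
Conditions: 18 (2 equiv), NiBr2(dme) (5 mol%), 4,4′-di-tert-butyl-2,2′-bipyridine (5 mol%), Ir(ppy)3 (1 mol%), t-BuNH(i-Pr) (2 equiv), DMF, blue LEDs (450 nm), 25 °C
Reagents that add atoms: none
Why: Proposed new method: photosensitised nickel-catalysed C(sp2)–O coupling of a carboxylic acid, known for aryl bromides, is applied here to an alkenyl bromide (an α-bromoacrylate); zerovalent nickel adds oxidatively into the activated C–Br bond, bromide is exchanged for propanoate, and triplet energy transfer from excited Ir(ppy)3 to the alkenyl divalent nickel carboxylate triggers C–O reductive elimination with retention, making the bond that becomes O1–C5 of the butenolide with oxygen trans to the side chain; if the alkenylnickel equilibrated through its O-bound allenoate form, the bulky ligated nickel would still sit trans to the branched chain, so kinetic retention and thermodynamics give the same (E) enol ester; the closest known reactions are the nickel/photosensitiser esterification of aryl bromides and copper-catalysed O-vinylation of carboxylates.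

**Step 9**
Reactants: 19 methyl (2E,4S,8E,12E)-15-(furan-3-yl)-4,8,12-trimethyl-2-(propanoyloxy)pentadeca-2,8,12-trienoate
Product: 20 (5E)-5-[(2S,6E,10E)-13-(furan-3-yl)-2,6,10-trimethyltrideca-6,10-dien-1-ylidene]-4-hydroxy-3-methylfuran-2(5H)-one
Conditions: LiN(SiMe3)2 (2.2 equiv), THF, −78 to 0 °C; then cold 1 M HCl; kept cold and dark
Reagents that add atoms: none
Why: Lacey–Dieckmann cyclisation: the propanoate enolate attacks the geminal methyl ester to close the butenolide ring, formation of the acidic tetronate drives it, the exocyclic alkene geometry is carried over unchanged, and the tertiary allylic C–H is held in the alkene plane by allylic strain so the stereocentre is not deprotonated.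

**Step 10**
Reactants: 20 (5E)-5-[(2S,6E,10E)-13-(furan-3-yl)-2,6,10-trimethyltrideca-6,10-dien-1-ylidene]-4-hydroxy-3-methylfuran-2(5H)-one; 21 15-methylhexadecanoic acid
Product: 22 (2E)-2-[(2S,6E,10E)-13-(furan-3-yl)-2,6,10-trimethyltrideca-6,10-dien-1-ylidene]-4-methyl-5-oxo-2,5-dihydrofuran-3-yl 15-methylhexadecanoate (target)
Conditions: 21 (1.2 equiv), EDC·HCl (1.3 equiv), DMAP (5 mol%), CH2Cl2, 0 °C
Reagents that add atoms: none
Why: Carbodiimide esterification (Steglich-type) acylates the acidic 4-hydroxyl of the tetronic acid, C-acylation at C3 being blocked by the methyl group, and neither the stereocentre nor any alkene is touched.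

**Compound list**
1 | geranyl acetate | CC(C)=CCC/C(C)=C/COC(C)=O | starting material
2 | (2E)-3-methyl-6-oxohex-2-en-1-yl acetate | O=CCC/C(C)=C/COC(C)=O | intermediate
3 | (4E)-6-acetoxy-4-methylhex-4-enoic acid | OC(=O)CC/C(C)=C/COC(C)=O | intermediate
4 | 3-(chloromethyl)furan | ClCc1ccoc1 | starting material
5 | (furan-3-ylmethyl)magnesium chloride | Cl[Mg]Cc1ccoc1 | intermediate
6 | (4E)-7-(furan-3-yl)-4-methylhept-4-enoic acid | OC(=O)CC/C(C)=C/CCc1ccoc1 | intermediate
7 | 5-chloropent-1-yne | ClCCCC#C | starting material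
8 | [(1E)-5-chloro-2-methylpent-1-en-1-yl]dimethylalane | ClCCC/C(C)=C/[Al](C)C | intermediate
9 | (1E)-5-chloro-1-iodo-2-methylpent-1-ene | ClCCC/C(C)=C/I | intermediate
10 | 1,3-dioxoisoindolin-2-yl (4E)-7-(furan-3-yl)-4-methylhept-4-enoate | O=C(CC/C(C)=C/CCc1ccoc1)ON1C(=O)c2ccccc2C1=O | intermediate
11 | 3-[(3E,7E)-11-chloro-4,8-dimethylundeca-3,7-dien-1-yl]furan | ClCCC/C(C)=C/CC/C(C)=C/CCc1ccoc1 | intermediate
12 | ethyl (2S)-2-{[(trifluoromethyl)sulfonyl]oxy}propanoate | CCOC(=O)[C@H](C)OS(=O)(=O)C(F)(F)F | starting material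
13 | [(4E,8E)-11-(furan-3-yl)-4,8-dimethylundeca-4,8-dien-1-yl]magnesium chloride | Cl[Mg]CCC/C(C)=C/CC/C(C)=C/CCc1ccoc1 | intermediate
14 | ethyl (2S,6E,10E)-13-(furan-3-yl)-2,6,10-trimethyltrideca-6,10-dienoate | CCOC(=O)[C@@H](C)CCC/C(C)=C/CC/C(C)=C/CCc1ccoc1 | intermediate
15 | (2S,6E,10E)-13-(furan-3-yl)-2,6,10-trimethyltrideca-6,10-dienal | O=C[C@@H](C)CCC/C(C)=C/CC/C(C)=C/CCc1ccoc1 | intermediate
16 | methyl 2-[bis(2,2,2-trifluoroethoxy)phosphoryl]-2-bromoacetate | COC(=O)C(Br)P(=O)(OCC(F)(F)F)OCC(F)(F)F | starting material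
17 | methyl (2E,4S,8E,12E)-2-bromo-15-(furan-3-yl)-4,8,12-trimethylpentadeca-2,8,12-trienoate | COC(=O)/C(Br)=C\[C@@H](C)CCC/C(C)=C/CC/C(C)=C/CCc1ccoc1 | intermediate
18 | propanoic acid | CCC(=O)O | starting material
19 | methyl (2E,4S,8E,12E)-15-(furan-3-yl)-4,8,12-trimethyl-2-(propanoyloxy)pentadeca-2,8,12-trienoate | COC(=O)/C(OC(=O)CC)=C\[C@@H](C)CCC/C(C)=C/CC/C(C)=C/CCc1ccoc1 | intermediate
20 | (5E)-5-[(2S,6E,10E)-13-(furan-3-yl)-2,6,10-trimethyltrideca-6,10-dien-1-ylidene]-4-hydroxy-3-methylfuran-2(5H)-one | CC1=C(O)/C(=C\[C@@H](C)CCC/C(C)=C/CC/C(C)=C/CCc2ccoc2)OC1=O | intermediate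
21 | 15-methylhexadecanoic acid | OC(=O)CCCCCCCCCCCCCC(C)C | starting material
22 | (2E)-2-[(2S,6E,10E)-13-(furan-3-yl)-2,6,10-trimethyltrideca-6,10-dien-1-ylidene]-4-methyl-5-oxo-2,5-dihydrofuran-3-yl 15-methylhexadecanoate | CC1=C(OC(=O)CCCCCCCCCCCCCC(C)C)/C(=C\[C@@H](C)CCC/C(C)=C/CC/C(C)=C/CCc2ccoc2)OC1=O | target

**Step count and risks**
Total: 10 steps. Longest linear sequence: 9 steps (steps 1, 2, 4, 5, 6, 7, 8, 9, 10 from geranyl acetate).

Step 8 (the proposed new step). The excited sensitiser may reduce the bromoacrylate directly (hydrodebromination), or C–O reductive elimination from the alkenylnickel may be slow. The fallback uses known chemistry and reverses the polarity at the alkenyl carbon. It sets out from 17. Miyaura borylation (B2pin2, PdCl2(dppf), KOPh, toluene, 50 °C) gives with retention methyl (2Z,4S,8E,12E)-15-(furan-3-yl)-4,8,12-trimethyl-2-(4,4,5,5-tetramethyl-1,3,2-dioxaborolan-2-yl)pentadeca-2,8,12-trienoate F4. KHF2 in aqueous methanol converts it into potassium trifluoro[(2Z,4S,8E,12E)-15-(furan-3-yl)-1-methoxy-4,8,12-trimethyl-1-oxopentadeca-2,8,12-trien-2-yl]borate F5. Copper-catalysed oxidative acyloxylation of the alkenyltrifluoroborate with 18 (CuBr, DMAP, O2, molecular sieves, CH2Cl2) then gives the enol ester with retention and comes back to the route at 19.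

Step 4. The homoallylic radical may dimerise or be reduced, and an excess of 9 is needed. The fallback replaces the radical coupling by a polar organozinc cross-coupling. It sets out from 6. Esterification with N-hydroxypyridine-2-thione (DCC, CH2Cl2, dark) gives 2-thioxopyridin-1(2H)-yl (4E)-7-(furan-3-yl)-4-methylhept-4-enoate F1. Visible-light Barton decarboxylation in the presence of iodoform gives 3-[(3E)-6-iodo-4-methylhex-3-en-1-yl]furan F2. Zinc insertion (Zn dust, LiCl, THF) gives [(3E)-6-(furan-3-yl)-3-methylhex-3-en-1-yl]zinc iodide F3. Negishi coupling with 9 (Pd(PPh3)4, THF, rt) comes back to the route at 11.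

Step 9. The enol-ester enolate may lose methylketene instead of cyclising, or the base may erode the stereocentre by γ-deprotonation. The fallback takes the ring from a pre-formed tetronate and corrects the geometry afterwards. It sets out from 15. Commercial 4-methoxy-3-methylfuran-2(5H)-one is lithiated (LiN(i-Pr)2, THF, −78 °C) to 5-lithio-4-methoxy-3-methylfuran-2(5H)-one F6. Addition to 15 gives the aldol 5-[(2S,6E,10E)-13-(furan-3-yl)-1-hydroxy-2,6,10-trimethyltrideca-6,10-dien-1-yl]-4-methoxy-3-methylfuran-2(5H)-one F7. Mesylation (MsCl, Et3N) gives the corresponding methanesulfonate F8, and DBU eliminates it to (5Z)-5-[(2S,6E,10E)-13-(furan-3-yl)-2,6,10-trimethyltrideca-6,10-dien-1-ylidene]-4-methoxy-3-methylfuran-2(5H)-one F9. Demethylation with n-PrSLi gives (5Z)-5-[(2S,6E,10E)-13-(furan-3-yl)-2,6,10-trimethyltrideca-6,10-dien-1-ylidene]-4-hydroxy-3-methylfuran-2(5H)-one F10. UV irradiation (350 nm, benzene) to the photostationary Z/E mixture, chromatographic separation and recycling of F10 comes back to the route at 20. This fallback is not selective and depends on separating the isomers.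

**Further compounds**
F1 | step 4 | 2-thioxopyridin-1(2H)-yl (4E)-7-(furan-3-yl)-4-methylhept-4-enoate | O=C(CC/C(C)=C/CCc1ccoc1)On1ccccc1=S
F2 | step 4 | 3-[(3E)-6-iodo-4-methylhex-3-en-1-yl]furan | ICC/C(C)=C/CCc1ccoc1
F3 | step 4 | [(3E)-6-(furan-3-yl)-3-methylhex-3-en-1-yl]zinc iodide | I[Zn]CC/C(C)=C/CCc1ccoc1
F4 | step 8 | methyl (2Z,4S,8E,12E)-15-(furan-3-yl)-4,8,12-trimethyl-2-(4,4,5,5-tetramethyl-1,3,2-dioxaborolan-2-yl)pentadeca-2,8,12-trienoate | COC(=O)/C(B1OC(C)(C)C(C)(C)O1)=C\[C@@H](C)CCC/C(C)=C/CC/C(C)=C/CCc1ccoc1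
F5 | step 8 | potassium trifluoro[(2Z,4S,8E,12E)-15-(furan-3-yl)-1-methoxy-4,8,12-trimethyl-1-oxopentadeca-2,8,12-trien-2-yl]borate | COC(=O)/C([B-](F)(F)F)=C\[C@@H](C)CCC/C(C)=C/CC/C(C)=C/CCc1ccoc1.[K+]
F6 | step 9 | 5-lithio-4-methoxy-3-methylfuran-2(5H)-one | [Li]C1OC(=O)C(C)=C1OC
F7 | step 9 | 5-[(2S,6E,10E)-13-(furan-3-yl)-1-hydroxy-2,6,10-trimethyltrideca-6,10-dien-1-yl]-4-methoxy-3-methylfuran-2(5H)-one | COC1=C(C)C(=O)OC1C(O)[C@@H](C)CCC/C(C)=C/CC/C(C)=C/CCc1ccoc1
F8 | step 9 | (2S,6E,10E)-13-(furan-3-yl)-1-(3-methoxy-4-methyl-5-oxo-2,5-dihydrofuran-2-yl)-2,6,10-trimethyltrideca-6,10-dien-1-yl methanesulfonate | COC1=C(C)C(=O)OC1C(OS(C)(=O)=O)[C@@H](C)CCC/C(C)=C/CC/C(C)=C/CCc1ccoc1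
F9 | step 9 | (5Z)-5-[(2S,6E,10E)-13-(furan-3-yl)-2,6,10-trimethyltrideca-6,10-dien-1-ylidene]-4-methoxy-3-methylfuran-2(5H)-one | COC1=C(C)C(=O)O/C1=C\[C@@H](C)CCC/C(C)=C/CC/C(C)=C/CCc1ccoc1
F10 | step 9 | (5Z)-5-[(2S,6E,10E)-13-(furan-3-yl)-2,6,10-trimethyltrideca-6,10-dien-1-ylidene]-4-hydroxy-3-methylfuran-2(5H)-one | CC1=C(O)/C(=C/[C@@H](C)CCC/C(C)=C/CC/C(C)=C/CCc2ccoc2)OC1=O
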